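An hour is the unit to reckon in here, so each constant is best read as a time.

| setting | autumn | spring | midnight |
|---|---|---|---|
| substrate | 0.20 M | 0.20 M | 0.20 M |
| remark | one stirred flow tank at steady state, fed with the mixture as stated, mean residence time 2.5 h | a closed flask charged with all of it at once and left for 2.5 h | a single well-mixed tank run continuously and read at steady state, 12.5 h in it on average |
| time |  | 2.5 h |  |

- the set-up with the highest share of target in all that became target or side product or over-reaction product, at the outlet or at the end ("none" if the first two lie within 2 percentage points) (autumn / spring / midnight / none)
- share of target in all that became target or side product or over-reaction product, at the outlet or at the end, autumn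
- share of target in all that became target or side product or over-reaction product, at the outlet or at the end, spring
- share of target in all that became target or side product or over-reaction product, at the outlet or at the end, midnight

- a species is counted by the substrate in it: one idle adduct counts as two
- amounts and yields of target count idle adduct too
- the stated concentrations are those of everything mixed, before any reaction; amounts are the same in each set-up
- in an amount of target, one idle adduct counts as one target
- run time (spring): 2.5 h

    substrate ⇌ intermediate A (K1 = 8.53, k1 = 0.521 /h)
    intermediate A → intermediate B (k2 = 0.766 /h)
    intermediate B → intermediate C (k3 = 0.391 /h)
    intermediate C ⇌ intermediate D (K4 = 8.19, k4 = 0.199 /h)
    intermediate B → target (k5 = 0.0224 /h)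
    intermediate D → side product (k6 = 0.0135 /h)
    target → over-reaction product (k7 = 0.292 /h)
    substrate + target ⇌ idle adduct, settled at all times (K8 = 2.4 /M)

Substrate turns reversibly into intermediate A and A into intermediate B. B then splits: one way leads through intermediates C and D to the side product, the other to the target. The target goes on to the over-reaction product unless substrate holds it as idle adduct.

In the first instants of the spring flask, substrate leaves on a time of 1.92 h and A passes on in 1.31 h. At first A's fraction of the charge grows with time and B's with its square, and B's growth flattens later as B passes on; this reckoning takes the target's mean age at the end as roughly a third of the run, as an estimate. In the middle, B goes to C 17.5 times faster than to the target. The half-life of D by its last step is 51.3 h, far longer than the run, so this reckoning expects little side product in the spring flask. Substrate at its charged amount binds 0.480 adduct per free target, fewer as it falls.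

At the end, what counts is the exposure, the over-reaction constant times the time in the vessel, 0.730 for 2.5 h. In the spring flask, the target at its mean age keeps about 78.4 %. In a steady tank, target made per hour leaves either by the outlet or by over-reaction, so the target's share of those two is one over one plus the exposure. That gives 57.8 % for autumn, and 21.5 % for midnight. This reckoning omits adduct and side product, and it ranks spring first.

The forecast names spring, with 52.8 % for autumn, 81 % for spring and 8.5 % for midnight, on the ground that “a short batch with no back-mixing and plenty of substrate to hold target as adduct keeps the most”. Its tank figures lie below those reckoned here.

The simulation gives spring, with 52.8 % for autumn, 81.8 % for spring and 8.47 % for midnight.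

The time allowed is the main reason for what the spring flask keeps: left for 25.0 h instead of 2.5 h, its share falls from 81.8 % to 0.220 %, and its exposure rises from 0.730 to 7.30. In the autumn tank, the exposure of 0.730 gives by the rule 57.8 %, above the 52.8 % found. At 3 times the residence time the autumn exposure becomes 2.19, and the rule gives 31.3 %, against a simulated 17.6 %.

(The rate constants are invented; no experiment stands behind them.)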